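## The problem

The target 13 is a dimer of liquiritigenin: two 7-hydroxy-2-(4-hydroxyphenyl)chroman-4-one units joined by a single bond between C3 and C3'' (flavanone numbering, second half doubly primed, is used for the open-chain precursors as well). The four contiguous stereocentres C2, C3, C3'' and C2'' have the configuration (2S,3R,2''R,3''S), so both heterocycles are 2,3-trans, the halves are mirror images, the compound is meso, and only relative configuration has to be controlled. C3 and C3'' are the difficult pair, because they flank a freely rotating bond and no ring relates them. C2 and C2'' can be left to their C3 neighbours, since the 2,3-trans diequatorial flavanone is the stable arrangement and a 4'-hydroxyflavanone can equilibrate at C2 by reversible cleavage of C2–O1. The molecule is fragile: base opens the pyranone rings to chalcones and erases C2 and C3, C3–H is an enolisable α-hydrogen, the C4–C3–C3''–C4'' 1,4-diketone can close to a furan under strong acid, the benzylic C2–O1 ether is open to hydrogenolysis and to Lewis acids, and the free phenols are oxidisable. The enabling feature is that C2 and C2'' are benzylic and para to the ring B hydroxyl groups. Each O1–C2 bond is the formal 1,6-adduct of a ring A phenol to a para-quinone methide of ring B, so both pyranone rings can be closed oxidatively from a precursor in which C2 and C2'' are still methylene groups.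

## Retrosynthesis

**Target 13 to hexaphenol 9 (O1–C2 and O1''–C2'').** The two benzylic aryl ether bonds are cut first. This removes both heterocycles and both C2 stereocentres at once and leaves the acyclic meso diketone 9, whose only stereochemical content is the C3/C3'' relation. A cut at C3–C3'' would require dimerising a flavanone enolate, which ring-opens and offers no control of meso against racemic. In the forward direction each ring B is oxidised by two electrons to a para-quinone methide (10, then 12 after the half-closed stage 11), and the ortho hydroxyl of the neighbouring ketone adds to the methide carbon. All six phenols of 9 are left free, so that 13 leaves the cell as the final product. A C7 ether carried through the closure would force a dealkylation on the finished biflavanone, either by a Lewis acid or by hydrogenolysis next to the benzylic C2–O1 bond, and both are avoided. The reaction must oxidise ring B before ring A, close the ring faster than the quinone methide loses its C3 proton, give the trans ring, and stop before the product is oxidised further.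

**Hexaphenol 9 to hexabenzyl ether 8 (six O–benzyl bonds).** Benzyl ethers are chosen because they leave under neutral hydrogenolysis. Methyl ethers would need strong Lewis acids, which threaten the 1,4-diketone with furan formation, and acid-labile acetals would need protic acid with the same risk. Removing benzyl before the rings exist also keeps hydrogen and palladium away from the C2–O1 bonds of 13. Compound 8 has no free phenol and tolerates strong base.

**Hexabenzyl ether 8 to diketone 3 and two molecules of chloride 4 (C2–C3 and C2''–C3'').** Both benzylic side chains are cut from the α-carbons, which removes both stereocentres and leaves the symmetrical, achiral diketone 3. In the forward direction the dienediolate 5 is benzylated twice by way of enolate 6, one molecule of 4 for each α-carbon. The neighbouring option, forming C3–C3'' last by oxidative dimerisation of a dihydrochalcone enolate, is equally short and is held in reserve. Neither gives diastereocontrol in the bond-forming event. Meso 8 therefore forms beside its racemic diastereomer 7, and the plan asks the same step to convert 7 into 8 by base epimerisation of the unseparated mixture under crystallisation of the meso isomer.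

**Diketone 3 to two molecules of ketone 1 (C3–C3'').** The central bond is made by copper-mediated oxidative coupling of two molecules of enolate 2. A Friedel–Crafts bis-acylation of a resorcinol diether would be as short, but the AlCl3 it needs strips benzyl ethers. It would force methyl ethers and bring back the Lewis-acid deprotection. Ketone 1 and chloride 4 are catalogue compounds.

## Roads not taken

Alternative 1: The cut is at C2–C3 and C2''–C3'', with the four stereocentres placed on a cyclohexene. (1E,3E)-1,4-Bis[4-(benzyloxy)phenyl]buta-1,3-diene A1 and maleic anhydride A2 would combine in an endo Diels–Alder reaction to the all-cis anhydride A3.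
- Merits: the cycloaddition is a textbook reaction for 1,4-diarylbutadienes, and one concerted step fixes all four centres. The cis-fused anhydride makes C3/C3'' meso by symmetry, with no diastereomer to remove. On this point it is clearly better than the chosen plan, which obtains the meso relation by equilibration and crystallisation.
- Weak points: the two alkene carbons are surplus and each must be replaced by oxygen, which means oxidative cleavage followed by a carbon-to-oxygen migration at two benzylic positions. Two ring A units must then be attached to the carbonyls of a hindered cis-diacyl system that epimerises readily, and the aryl ether bonds still have to be made.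
- Comparison: the chosen plan answers with four steps and no excised atoms.

Alternative 2: The cut is at C3–C3'' together with a sacrificial C2–C2'' bond. The bis-chalcone A4, whose two 2'-oxygens are bridged by a naphthalene-1,8-dimethylene unit, would be irradiated (365 nm, or visible light with a triplet sensitiser) to the syn head-to-head cyclobutane A5.
- Merits: the template makes the cis-diaroyl cyclobutane, so the meso C3/C3'' relation is enforced and not merely isolated. The chalcone halves come from simple condensations.
- Weak points: the C2–C2'' bond of A5 must later be broken and replaced by two C–O bonds while the adjacent C3–C3'' bond survives. Oxidised or excited cyclobutanes prefer cycloreversion, which would break both bonds, so this step has no dependable basis. A tether through the 2'-oxygens sits far from the alkenes and competes with E/Z isomerisation. Putting the template on and taking it off costs further steps.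
- Comparison: the chosen plan concedes the stereocontrol advantage. It offers a closure of an established reactivity type and no bond that has to be made and then destroyed.

Alternative 3: The cut is at C8a–O1, C4a–C4 and O1–C2 in each half, with ring A introduced as an aryne. The dicesium salt of (2E,3E)-2,3-bis[4-(benzyloxy)benzylidene]succinic acid A6 would take up two molecules of 3-chloro-5-methoxybenzyne A8, released by fluoride from silyl triflate A7. Each aryne inserts into a carboxyl C–O bond and each phenoxide closes ring C by oxa-Michael addition, giving A9.
- Merits: this is the most convergent of the four plans. Six bonds and both chromanone systems arise in one flask from a Stobbe-type diacid, and the final ring closure is the classical flavanone closure. In bond-forming power it exceeds the chosen key step.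
- Weak points: all four stereocentres arise by conjugate addition and protonation, with nothing to set C3 against C3''. A meso/racemic mixture would have to be dealt with at the end, so it is no better than the chosen plan in stereocontrol. The chlorine that directs the aryne regiochemistry must be removed afterwards, and the C7 methyl ethers of A9 would need a Lewis-acid demethylation on the sensitive biflavanone. A7 is itself a multi-step reagent. Simple O-arylation without acyl transfer and anhydride formation from the diacid compete with the insertion.
- Comparison: the chosen plan offers cheap reagents, a stereodefined precursor before ring closure, and no step after it.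

Key step: step 4

Remark: compounds 6, 7, 10, 11 and 12 are racemic. Where a configuration is written, one enantiomer is drawn.

## Route

Step 1
Reactants: 1 2',4'-bis(benzyloxy)acetophenone (two molecules)
Product: 3 1,4-bis[2,4-bis(benzyloxy)phenyl]butane-1,4-dione, via lithium enolate 2 (not isolated)
Conditions: LiN(iPr)2 (1.1 equiv), THF, −78 °C; then CuCl2 (1.1 equiv) in DMF, −78 °C to rt
Reagents that add atoms: 2',4'-bis(benzyloxy)acetophenone (the second molecule of 1), CC(=O)c1ccc(OCc2ccccc2)cc1OCc1ccccc1
Why: Oxidative homocoupling of a ketone enolate: divalent copper (CuCl2) oxidises the lithium enolate 2 and the α-carbons of two molecules join to the symmetrical 1,4-diketone, a reaction for which aryl methyl ketones are the standard substrates. The benzyl ethers are inert to the amide base at −78 °C and no stereocentre is formed.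

Step 2
Reactants: 3 1,4-bis[2,4-bis(benzyloxy)phenyl]butane-1,4-dione; 4 4-(benzyloxy)benzyl chloride (two molecules)
Product: 8 meso-(2R,3S)-2,3-bis[4-(benzyloxy)benzyl]-1,4-bis[2,4-bis(benzyloxy)phenyl]butane-1,4-dione, via dilithium dienediolate 5 (not isolated), via monobenzylated lithium enolate 6 (not isolated), via racemic diastereomer 7 (not isolated)
Conditions: LiN(iPr)2 (2.2 equiv), THF, −78 to −30 °C; then 4 (2.3 equiv), DMPU, −78 °C to rt; aqueous work-up; then DBU (0.2 equiv), iPrOH/toluene, 60 °C to rt, crystallisation of 8
Reagents that add atoms: 4-(benzyloxy)benzyl chloride (the second molecule of 4), ClCc1ccc(OCc2ccccc2)cc1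
Why: Double C-alkylation of a 1,4-diketone dienediolate, the diketone counterpart of succinate dianion alkylation: the first benzylation leaves the second enolate (6) in place, so the second benzyl group enters at the other α-carbon. Both stereocentres are created without control, so meso 8 should form together with racemic 7; the unseparated crude mixture is therefore equilibrated with catalytic DBU through the ketone enolate in a medium in which the centrosymmetric meso isomer is expected to be the less soluble, so that 7 should drain into crystalline 8 (crystallisation-induced diastereomer transformation).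

Step 3
Reactants: 8 meso-(2R,3S)-2,3-bis[4-(benzyloxy)benzyl]-1,4-bis[2,4-bis(benzyloxy)phenyl]butane-1,4-dione
Product: 9 meso-(2R,3S)-1,4-bis(2,4-dihydroxyphenyl)-2,3-bis(4-hydroxybenzyl)butane-1,4-dione
Conditions: H2 (1 atm), 10% Pd/C, THF/MeOH (1:1), rt
Reagents that add atoms: none
Why: Hydrogenolysis of six aryl benzyl ethers under neutral conditions. The 2,4-dihydroxyphenyl ketones that emerge are chelated vinylogous acids and should resist reduction at 1 atm, and no acid or base is present that could epimerise C3/C3'' or trigger Paal–Knorr furan formation.

Step 4
Reactants: 9 meso-(2R,3S)-1,4-bis(2,4-dihydroxyphenyl)-2,3-bis(4-hydroxybenzyl)butane-1,4-dione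
Product: 13 meso-(2S,3R,2''R,3''S)-7,7''-dihydroxy-2,2''-bis(4-hydroxyphenyl)-3,3''-bichroman-4,4''-dione, via first quinone methide 10 (not isolated), via half-closed monoflavanone 11 (not isolated), via second quinone methide 12 (not isolated)
Conditions: undivided cell, graphite anode, Pt cathode, constant current (about 2 mA cm−2), 4.0–4.2 F mol−1 with HPLC control, Bu4NBF4 (0.05 M), (CF3)2CHOH (HFIP)/MeCN (4:1), AcOH (2 vol%), 5 mM, 0 °C; then rt, 12 h, no current
Reagents that add atoms: none
Why: Two-electron, two-proton anodic oxidation of each ring B para-alkylphenol gives a phenoxonium ion that loses its benzylic proton to a para-quinone methide (10, then 12); the neighbouring ring A hydroxyl adds 1,6 to the methide carbon, forming O1–C2 and then O1''–C2'', while protons are reduced to H2 at the cathode. The closest known reaction type is the oxidative (anodic or quinone-mediated) cyclisation of 4-hydroxybenzyl-substituted phenols and 2'-hydroxydihydrochalcones to 2-arylchromans and flavanones through quinone methides. Each pyranone ring closes 6-exo-trig onto the exocyclic double bond of the methide; closure by the distal phenol would need a seven-membered ring and should not compete. C2 and C2'' are each set by the adjacent C3 centre: allylic strain holds C3–H in the plane of the quinone methide, so the tethered oxygen attacks the face that leaves the aryl group and the C3 substituent diequatorial (2,3-trans), and because a 4'-hydroxyflavanone re-ionises at C2–O1 in HFIP, any cis ring should drain to trans during the current-free hold. C3 and C3'' are not touched, so the meso relation of 9 is carried into 13 provided ring closure outruns tautomerisation of the quinone methide to the α-benzylidene ketone, which is why the medium is weakly acidic and free of base. Oxidation of ring B before ring A is secured by the substrate: both ring A hydroxyls are conjugated with the C4 carbonyl and one is chelated to it, which should place their oxidation well above that of a para-alkylphenol. Selectivity against further oxidation of 11 and 13 rests on charge control, low current density and the somewhat higher potential of a phenol whose benzylic carbon already bears oxygen.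

## Compound list

1 | 2',4'-bis(benzyloxy)acetophenone | CC(=O)c1ccc(OCc2ccccc2)cc1OCc1ccccc1 | starting material
2 | lithium enolate of 1, lithium 1-[2,4-bis(benzyloxy)phenyl]ethen-1-olate | C=C(O[Li])c1ccc(OCc2ccccc2)cc1OCc1ccccc1 | intermediate
3 | 1,4-bis[2,4-bis(benzyloxy)phenyl]butane-1,4-dione | O=C(CCC(=O)c1ccc(OCc2ccccc2)cc1OCc1ccccc1)c1ccc(OCc2ccccc2)cc1OCc1ccccc1 | intermediate
4 | 4-(benzyloxy)benzyl chloride | ClCc1ccc(OCc2ccccc2)cc1 | starting material
5 | dilithium (1Z,3Z)-1,4-bis[2,4-bis(benzyloxy)phenyl]buta-1,3-diene-1,4-diolate | [Li]O/C(=C\C=C(/O[Li])c1ccc(OCc2ccccc2)cc1OCc1ccccc1)c1ccc(OCc2ccccc2)cc1OCc1ccccc1 | intermediate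
6 | monobenzylated lithium (Z)-enolate, racemic: lithium enolate of 2-[4-(benzyloxy)benzyl]-1,4-bis[2,4-bis(benzyloxy)phenyl]butane-1,4-dione at the unsubstituted α-carbon | [Li]O/C(=C\C(Cc1ccc(OCc2ccccc2)cc1)C(=O)c1ccc(OCc2ccccc2)cc1OCc1ccccc1)c1ccc(OCc2ccccc2)cc1OCc1ccccc1 | intermediate
7 | racemic (2R*,3R*)-2,3-bis[4-(benzyloxy)benzyl]-1,4-bis[2,4-bis(benzyloxy)phenyl]butane-1,4-dione, the diastereomer of 8 that forms beside it in step 2 and is epimerised to it in the same step | O=C(c1ccc(OCc2ccccc2)cc1OCc1ccccc1)[C@@H](Cc1ccc(OCc2ccccc2)cc1)[C@H](Cc1ccc(OCc2ccccc2)cc1)C(=O)c1ccc(OCc2ccccc2)cc1OCc1ccccc1 | intermediate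
8 | meso-(2R,3S)-2,3-bis[4-(benzyloxy)benzyl]-1,4-bis[2,4-bis(benzyloxy)phenyl]butane-1,4-dione | O=C(c1ccc(OCc2ccccc2)cc1OCc1ccccc1)[C@@H](Cc1ccc(OCc2ccccc2)cc1)[C@@H](Cc1ccc(OCc2ccccc2)cc1)C(=O)c1ccc(OCc2ccccc2)cc1OCc1ccccc1 | intermediate
9 | meso-(2R,3S)-1,4-bis(2,4-dihydroxyphenyl)-2,3-bis(4-hydroxybenzyl)butane-1,4-dione | Oc1ccc(C(=O)[C@@H](Cc2ccc(O)cc2)[C@@H](Cc2ccc(O)cc2)C(=O)c2ccc(O)cc2O)c(O)c1 | intermediate
10 | first quinone methide: 9 with one 4-hydroxybenzyl group oxidised to a (4-oxocyclohexa-2,5-dien-1-ylidene)methyl group, relative configuration of 9, racemic | Oc1ccc(C(=O)[C@@H](C=C2C=CC(=O)C=C2)[C@@H](Cc2ccc(O)cc2)C(=O)c2ccc(O)cc2O)c(O)c1 | intermediate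
11 | half-closed monoflavanone: 2,3-trans-7-hydroxy-2-(4-hydroxyphenyl)-3-[1-(2,4-dihydroxyphenyl)-3-(4-hydroxyphenyl)-1-oxopropan-2-yl]chroman-4-one, C3/C3'' relation as in 9, racemic | O=C1c2ccc(O)cc2O[C@H](c2ccc(O)cc2)[C@H]1[C@@H](Cc1ccc(O)cc1)C(=O)c1ccc(O)cc1O | intermediate
12 | second quinone methide: 11 with the remaining 4-hydroxybenzyl group oxidised to a (4-oxocyclohexa-2,5-dien-1-ylidene)methyl group, racemic | O=C1c2ccc(O)cc2O[C@H](c2ccc(O)cc2)[C@H]1[C@@H](C=C1C=CC(=O)C=C1)C(=O)c1ccc(O)cc1O | intermediate
13 | meso-(2S,3R,2''R,3''S)-7,7''-dihydroxy-2,2''-bis(4-hydroxyphenyl)-3,3''-bichroman-4,4''-dione (CNP0231820.1; both rings 2,3-trans) | O=C1c2ccc(O)cc2O[C@H](c2ccc(O)cc2)[C@H]1[C@@H]1C(=O)c2ccc(O)cc2O[C@H]1c1ccc(O)cc1 | target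

## Step count and least certain steps

Total: 4 steps. Longest linear sequence: 4 steps (1 → 3 → 8 → 9 → 13).

**Step 4 (key step).** Four processes threaten it.
- Further oxidation: the ring B phenol of 11 or 13 oxidises at nearly the same potential as that of 9, and loss of C2–H would lead to flavone-type unsaturation.
- Loss of the C3 proton from a quinone methide: this gives the α-benzylidene ketone, whose later oxa-Michael closure would scramble C3 and erode the meso purity.
- Passivation of the anode by phenoxyl radical coupling.
- Competing oxidation of the ring A resorcinol units once 9 is depleted.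

Fallback: the approach changes from electrode and free quinone methide to quinone-mediated hydride abstraction on a substrate whose ring B oxygen stays masked. It sets out from 8. MgBr2·OEt2 (toluene/Et2O, reflux) should remove only the two chelated ortho benzyl ethers and give meso-1,4-bis[4-(benzyloxy)-2-hydroxyphenyl]-2,3-bis[4-(benzyloxy)benzyl]butane-1,4-dione F1. DDQ (1,4-dioxane, 60 °C) should abstract hydride from each 4-benzyloxybenzyl methylene, and the ortho phenol should capture the cation to give 7,7'',4',4'''-tetra-O-benzyl-13 F2, the known flavan and flavanone closure. Hydrogenolysis (H2, Pd/C, EtOAc/MeOH, stopped after four equivalents) returns to the route at 13. Its price is that the benzylic C2–O1 bonds are then exposed to hydrogen and palladium.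

**Step 2.** The electron-rich dienediolate 5 may transfer an electron to the benzylic chloride, giving reductive coupling of 4 and an enedione. Proton exchange between enolates may lead to geminal dialkylation, and O-alkylation may intrude. The alkylation itself is not expected to favour the meso isomer, and the conversion of 7 into 8 depends on the meso isomer crystallising first, which cannot be predicted. Should the racemate prove the less soluble, 8 would have to be taken from the mother liquor by chromatography and recovered 7 re-equilibrated with DBU in solution.

Fallback: the order of bond formation is reversed, setting out from 1. Its enolate 2 is benzylated once with 4 to 1-[2,4-bis(benzyloxy)phenyl]-3-[4-(benzyloxy)phenyl]propan-1-one F3. The lithium enolate of this ketone is then dimerised oxidatively with CuCl2, the standard route to 2,3-disubstituted 1,4-diketones. This returns to the route at 8, again as a mixture with 7 that enters the same DBU equilibration and crystallisation.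

**Step 1.** The oxidative coupling may stall through α-chlorination of the ketone by CuCl2, enolate protonation or aldol self-condensation.

Fallback: the oxidation is replaced by a polar alkylation, setting out from 1. α-Bromination (CuBr2, EtOAc/CHCl3, reflux) gives 2-bromo-1-[2,4-bis(benzyloxy)phenyl]ethan-1-one F4. Enolate 2, generated from a second portion of 1, displaces the bromide and returns to the route at 3.

## Further compounds

F1 | step 4 | meso-1,4-bis[4-(benzyloxy)-2-hydroxyphenyl]-2,3-bis[4-(benzyloxy)benzyl]butane-1,4-dione | O=C(c1ccc(OCc2ccccc2)cc1O)[C@@H](Cc1ccc(OCc2ccccc2)cc1)[C@@H](Cc1ccc(OCc2ccccc2)cc1)C(=O)c1ccc(OCc2ccccc2)cc1O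
F2 | step 4 | meso-(2S,3R,2''R,3''S)-7,7''-bis(benzyloxy)-2,2''-bis[4-(benzyloxy)phenyl]-3,3''-bichroman-4,4''-dione | O=C1c2ccc(OCc3ccccc3)cc2O[C@H](c2ccc(OCc3ccccc3)cc2)[C@H]1[C@@H]1C(=O)c2ccc(OCc3ccccc3)cc2O[C@H]1c1ccc(OCc2ccccc2)cc1
F3 | step 2 | 1-[2,4-bis(benzyloxy)phenyl]-3-[4-(benzyloxy)phenyl]propan-1-one | O=C(CCc1ccc(OCc2ccccc2)cc1)c1ccc(OCc2ccccc2)cc1OCc1ccccc1
F4 | step 1 | 2-bromo-1-[2,4-bis(benzyloxy)phenyl]ethan-1-one | O=C(CBr)c1ccc(OCc2ccccc2)cc1OCc1ccccc1
A1 | alternative 1 | (1E,3E)-1,4-bis[4-(benzyloxy)phenyl]buta-1,3-diene | O(Cc1ccccc1)c1ccc(/C=C/C=C/c2ccc(OCc3ccccc3)cc2)cc1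
A2 | alternative 1 | maleic anhydride | O=C1OC(=O)C=C1
A3 | alternative 1 | all-cis 3,6-bis[4-(benzyloxy)phenyl]cyclohex-4-ene-1,2-dicarboxylic anhydride | O=C1OC(=O)[C@@H]2[C@H]1[C@H](c1ccc(OCc3ccccc3)cc1)C=C[C@@H]2c1ccc(OCc2ccccc2)cc1
A4 | alternative 2 | 1,8-bis({5-(benzyloxy)-2-[(2E)-3-(4-benzyloxyphenyl)prop-2-enoyl]phenoxy}methyl)naphthalene | O=C(/C=C/c1ccc(OCc2ccccc2)cc1)c1ccc(OCc2ccccc2)cc1OCc1cccc2cccc(COc3cc(OCc4ccccc4)ccc3C(=O)/C=C/c3ccc(OCc4ccccc4)cc3)c12
A5 | alternative 2 | template-bridged syn head-to-head cyclobutane photodimer (cis-diaroyl, cis-diaryl) | O=C1c2ccc(OCc3ccccc3)cc2OCc2cccc3cccc(COc4cc(OCc5ccccc5)ccc4C(=O)[C@@H]4[C@@H](c5ccc(OCc6ccccc6)cc5)[C@@H](c5ccc(OCc6ccccc6)cc5)[C@H]14)c23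
A6 | alternative 3 | (2E,3E)-2,3-bis[4-(benzyloxy)benzylidene]succinic acid | OC(=O)/C(=C/c1ccc(OCc2ccccc2)cc1)/C(=C\c1ccc(OCc2ccccc2)cc1)C(=O)O
A7 | alternative 3 | 3-chloro-5-methoxy-2-(trimethylsilyl)phenyl trifluoromethanesulfonate | COc1cc(Cl)c([Si](C)(C)C)c(OS(=O)(=O)C(F)(F)F)c1
A8 | alternative 3 | 3-chloro-5-methoxybenzyne | COC1=CC#CC(Cl)=C1
A9 | alternative 3 | 5,5''-dichloro-7,7''-di-O-methyl-4',4'''-di-O-benzyl derivative of 13 | O=C1c2c(Cl)cc(OC)cc2O[C@H](c2ccc(OCc3ccccc3)cc2)[C@H]1[C@@H]1C(=O)c2c(Cl)cc(OC)cc2O[C@H]1c1ccc(OCc2ccccc2)cc1
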